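The rate constants are made up; no experiment stands behind them.

In a one-step world the substrate becomes intermediate and stops there. This flask adds a catalyst that turns intermediate into target and also dies.

substrate 15 mM; free catalyst 7.5 µM; time 25 min

    substrate → intermediate (k1 = 0.124 /s)
    free catalyst + target → spent catalyst B (k2 = 4.53 /M/s)
    free catalyst → spent catalyst A (k3 = 0.0863 /s)
    free catalyst + intermediate → free catalyst + target (k4 = 4530 /M/s)

- at 25 min, what has stopped the reaction, if anything has (all of the substrate has reacted / it is still moving)
- how much of the substrate has reacted by 25 min
- how much target there is at 25 min, in percent of the substrate charged
- amount of target if the flask were left three thousand times as long, in percent of the substrate charged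

- the reaction counts as stopped when no species that holds the substrate changes by six tenths of a point or more over the second half of the time
- run time (flask): 25 min

The substrate half-life of 0.093 min is short against 25 min, so by this reckoning 100% has reacted at the asked time.

The target is a question of exposure. Intermediate is consumed pseudo-first-order, with rate constant k4 times the free catalyst. If the catalyst dies by its own first-order step, the time integral of that rate from the start is the catalyst dose, 0.394. The catalyst decays while the substrate is still reacting, and intermediate born later meets less of this dose. Averaging over the births, which follow the substrate's decay, multiplies the dose by k1/(k1+k3). This gives 0.232, the delivered dose: the mean exposure of the intermediate to catalyst over the catalyst's lifetime. The fraction of the charge becoming target is then about one minus the exponential of minus that dose.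

| Flask as built up | Target, fraction of the charge |
|---|---|
| substrate step by itself | none |
| plus catalysed step, catalyst undying | 100% |
| plus catalyst death, substrate converted at once | 32.6% |
| plus substrate at its real rate | 20.7% |

The last process, catalyst lost to target, runs at 0.0141 /s per catalyst at that target level, slower than 0.0863 /s. It should therefore lower the figure slightly, and this reckoning commits to a little under 20.7%. The catalyst half-life by its own first-order step, 0.134 min, is far shorter than the time, so the long-term target should equal the target at the asked time.

The forecast's target lies lower than this reckoning's. The forecast says all of the substrate has reacted, with conversion 100%, target 18% and long-term target 18%, on the ground that “waiting longer adds nothing because no catalyst is left”.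

In the flask all of the substrate has reacted, with conversion 100%, target 18.8% and long-term target 18.8%. The target in this flask stands the same at 250 min as at 25.0 min. At 25.0 min this flask holds spent catalyst B at 5.11% of the catalyst charged, less than the 94.9% of spent catalyst A. The neighbour flask charged with 0.0045 mM of free catalyst has a delivered dose of 0.139, which reckons to 13.0% target. That neighbour flask gives 12.2% target, with spent catalyst B at 3.34% of the catalyst charged.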